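Per unit of starting material charged, a repeat of this run turns on the part that the protic impurity leaves free, taking one starting material per impurity. This live fraction 80.0% is one minus the impurity charged over the starting material charged, worked out here for the flask.

| flask | starting material | protic impurity | remark | time |
|---|---|---|---|---|
| elm | 0.80 M | 0.080 M | run made earlier |  |
| larch | 0.80 M | 0.12 M | run made earlier |  |
| maple | 1.6 M | 0.16 M | run made earlier |  |
| flask | 0.80 M | 0.160 M |  | 10 h |

1. ratio of target to isomer of the product A at 20 s
2. ratio of target to isomer of the product A at 10 h
3. which of target and isomer of the product A there is more of at 10 h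

- the analysis behind the earlier runs scatters by 0.3 percentage points, standard deviation
- candidate steps: starting material <-> target; target <-> isomer of the product A; isomer of the product A <-> isomer of the product B; isomer of the product B <-> starting material; starting material + protic impurity -> quenched substrate; target <-> isomer of the product C

The flask looks nearly like larch, so larch is the run to read.

| run | time / h | target / % | isomer of the product A / % |
|---|---|---|---|
| elm | 1.50 | 9.1 | 5.3 |
| elm | 3.00 | 8.7 | 5.0 |
| elm | 5.00 | 9.0 | 4.7 |
| elm | 6.00 | 9.5 | 4.9 |
| elm | 8.00 | 9.1 | 4.9 |
| larch | 0.667 | 10.4 | 7.7 |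
| larch | 2.00 | 9.0 | 4.6 |
| larch | 4.00 | 8.5 | 4.4 |
| larch | 6.00 | 8.6 | 4.4 |
| larch | 8.00 | 8.5 | 4.9 |
| maple | 0.667 | 10.4 | 7.8 |
| maple | 2.00 | 9.7 | 4.6 |
| maple | 4.00 | 9.1 | 4.8 |
| maple | 6.00 | 9.0 | 4.8 |
| maple | 8.00 | 9.7 | 5.1 |

(each reading ± 0.3 percentage points)

Larch's overshoot at 0.667 h has largely faded by 2.00 h, so the sharing among isomers looks quick against the 10 h of the flask. My own reckoning takes that sharing as complete at 10 h. The last three larch readings of target average 8.53%, and larch's live fraction is 85.0%, so target reads 10.0% of the live part.

The flask keeps less live material than larch, so it should end lower, near 8.03% target. The late larch ratio of target to isomer of the product A reads 1.87. Held in the flask, it gives 4.30% of isomer of the product A, with target ahead. This reckoning offers nothing for 20 s.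

The forecast gives a ratio of 50 there (10 to 300), 1.87 at 10 h (1.7 to 2.05), and target ahead: “The impurity therefore removes substrate quickly, and the remainder equilibrates.”

The flask gives a ratio of 46.6 at 20 s and 1.88 at 10 h, with target at 8.17% and isomer of the product A at 4.34%. At 10.0 h the protic impurity, the limiting reagent of the quench, stands at 0% of its charge, and quenched substrate at 20.0%, which is the complement of the live fraction, 20.0%.

    starting material ⇌ target (K = 2.30, k = 0.165 min⁻¹)
    target ⇌ isomer of the product A (K = 0.532, k = 0.0355 min⁻¹)
    isomer of the product A ⇌ isomer of the product B (K = 0.618, k = 0.211 min⁻¹)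
    isomer of the product B ⇌ starting material (k = 0.0606 min⁻¹)
    starting material + protic impurity → quenched substrate (k = 0.515 L mol⁻¹ min⁻¹)
    target ⇌ isomer of the product C (K = 7.50, k = 0.154 min⁻¹)

The neighbour flask with 0.48 M of starting material has a live fraction of 66.7%, which gives 6.67% target. Computed, it ends at 6.82% target, with the ratio at 1.88.

The runs stem from a simulated flask for an exercise, noise included.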